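Retrosynthetic cuts, in this order: the phenol O–Si bond; C5'–C6' (allyl–vinyl coupling); the C5'–Br bond, back through C5'–OH to the (E)-methyl C–H of a prenyl terminus; O1–C8a together with C8–CH3 (one aryne operation); C4–C4a (aryl–alkyne coupling, the alkyne being the precursor of the (Z)-C3=C4 bond).
Feature used: on the benzene ring C8a (which carries O1) and C8 (which carries the methyl group) are neighbours, and C8a is linked to C4a by the chain O1–C2–C3=C4. An aryne across C8–C8a with the carbinol tethered from C4a can therefore accept O1 and CH3 in a single step that closes the pyran ring.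
Forward: geraniol gives (S)-3,7-dimethyloct-6-en-1-yn-3-ol, which is used twice; hydroquinone gives a 2-bromo-6-iodoaryl tosylate; Sonogashira coupling and semihydrogenation join them. The aryne step forms the only new ring (the 2H-pyran ring of the chromene). The chain is then grown by allylic oxidation, bromination and Stille coupling with the (E)-stannane of the same alkynol, and the phenol is unmasked last.
Stereochemistry: C2 and C8' (both S) come from one Sharpless epoxidation of geraniol with L-(+)-diethyl tartrate, and neither C–O bond is broken afterwards. C3'=C4' (E) comes from the site selectivity of SeO2, and C6'=C7' (E) from syn-hydrostannation and a stereoretentive coupling.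

Key step: step 10

Remarks on the chemistry
- Numbering: chromene atoms are O1, C2, C3, C4, C4a, C5–C8, C8a; side-chain carbons are C1'–C13', counted from C2.
- Configuration: by the CIP rules the target is (2S,8'S). Both centres have the spatial arrangement of the (S)-alkynol 6, because the ethynyl group, the vinyl groups and ring carbon C3 all rank between oxygen and the CH2 chain.
- Because 6 is built in twice, any minor enantiomer of 6 should end up mainly in diastereomers of the target, not in its enantiomer.
- 2H-Chromenes can open photochemically at O1–C2, so compounds 19–24 are handled with exclusion of light.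

Step 1
Reactants: 1 geraniol
Product: 2 [(2S,3S)-3-methyl-3-(4-methylpent-3-en-1-yl)oxiran-2-yl]methanol
Conditions: Ti(OiPr)4 (5 mol%), L-(+)-diethyl tartrate (6 mol%), t-BuOOH, 4 Å molecular sieves, CH2Cl2, −20 °C
Reagents that add atoms: tert-butyl hydroperoxide, CC(C)(C)OO
Why: Sharpless asymmetric epoxidation: the complex formed from Ti(OiPr)4 and the tartrate binds the allylic hydroxyl and delivers oxygen to one face of the C2=C3 alkene only, so L-(+)-diethyl tartrate should give the (2S,3S)-epoxide and set the quaternary carbon that becomes both stereocentres of the target, while the remote C6=C7 alkene is untouched.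

Step 2
Reactants: 2 [(2S,3S)-3-methyl-3-(4-methylpent-3-en-1-yl)oxiran-2-yl]methanol
Product: 3 (2R,3S)-2-(chloromethyl)-3-methyl-3-(4-methylpent-3-en-1-yl)oxirane
Conditions: PPh3, CCl4, NaHCO3, reflux
Reagents that add atoms: tetrachloromethane, ClC(Cl)(Cl)Cl
Why: Appel chlorination of the primary alcohol under buffered, near-neutral conditions should replace OH by Cl without opening the epoxide or touching either stereocentre (the descriptor at the CH carbon changes only because CH2Cl outranks the ring carbon).

Step 3
Reactants: 3 (2R,3S)-2-(chloromethyl)-3-methyl-3-(4-methylpent-3-en-1-yl)oxirane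
Product: 6 (3S)-3,7-dimethyloct-6-en-1-yn-3-ol, via chloroalkenyl lithium alkoxide 4 (not isolated), via dilithium alkynide alkoxide 5 (not isolated)
Conditions: n-BuLi (3.2 equiv), THF, −40 to 0 °C; then H2O
Reagents that add atoms: none
Why: Base-induced fragmentation of a 2,3-epoxy chloride to a propargylic alcohol: deprotonation next to chlorine opens the epoxide to 4, loss of HCl and deprotonation of the alkyne give 5, and the quench gives 6 with the C3–O bond, and hence the (S)-configuration, intact.

Step 4
Reactants: 7 hydroquinone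
Product: 8 4-[(triisopropylsilyl)oxy]phenol
Conditions: hydroquinone (3 equiv), i-Pr3SiCl (1 equiv), imidazole, DMF, rt
Reagents that add atoms: chlorotriisopropylsilane, CC(C)[Si](Cl)(C(C)C)C(C)C
Why: Statistical monosilylation: with the diol in excess the silyl chloride should meet mainly unsilylated hydroquinone, and the water-soluble excess is washed out.

Step 5
Reactants: 8 4-[(triisopropylsilyl)oxy]phenol
Product: 9 2-bromo-4-[(triisopropylsilyl)oxy]phenol
Conditions: NBS (1.0 equiv), i-Pr2NH (10 mol%), CH2Cl2, 0 °C
Reagents that add atoms: N-bromosuccinimide, BrN1C(=O)CCC1=O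
Why: Electrophilic aromatic bromination: the free hydroxyl is the stronger activator and the bulky silyl ether shields its own ortho positions, so one equivalent of NBS should brominate once, ortho to OH.

Step 6
Reactants: 9 2-bromo-4-[(triisopropylsilyl)oxy]phenol
Product: 10 2-bromo-6-iodo-4-[(triisopropylsilyl)oxy]phenol
Conditions: NIS (1.05 equiv), TsOH·H2O (10 mol%), MeCN, rt
Reagents that add atoms: N-iodosuccinimide, IN1C(=O)CCC1=O
Why: Electrophilic aromatic iodination at the one remaining position ortho to the free hydroxyl, which gives two different halogens flanking the oxygen so that the later coupling is chemoselective and not statistical.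

Step 7
Reactants: 10 2-bromo-6-iodo-4-[(triisopropylsilyl)oxy]phenol
Product: 11 2-bromo-6-iodo-4-[(triisopropylsilyl)oxy]phenyl 4-methylbenzenesulfonate
Conditions: TsCl, Et3N, DMAP (cat.), CH2Cl2, 0 °C to rt
Reagents that add atoms: 4-methylbenzenesulfonyl chloride, Cc1ccc(cc1)S(Cl)(=O)=O
Why: Sulfonylation of the acidic 2,6-dihalophenol: the tosylate is the leaving group of the later aryne formation, is inert in the palladium steps and keeps the phenol oxygen from cyclising onto the alkyne.

Step 8
Reactants: 11 2-bromo-6-iodo-4-[(triisopropylsilyl)oxy]phenyl 4-methylbenzenesulfonate, 6 (3S)-3,7-dimethyloct-6-en-1-yn-3-ol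
Product: 12 2-bromo-6-[(3S)-3-hydroxy-3,7-dimethyloct-6-en-1-yn-1-yl]-4-[(triisopropylsilyl)oxy]phenyl 4-methylbenzenesulfonate
Conditions: PdCl2(PPh3)2 (3 mol%), CuI (5 mol%), Et3N, THF, rt
Reagents that add atoms: none
Why: Sonogashira coupling: at room temperature oxidative addition is much faster at C–I than at C–Br or C–OTs, so only the iodide should be replaced, forming the future C4–C4a bond with the stereocentre of 6 as a spectator.

Step 9
Reactants: 12 2-bromo-6-[(3S)-3-hydroxy-3,7-dimethyloct-6-en-1-yn-1-yl]-4-[(triisopropylsilyl)oxy]phenyl 4-methylbenzenesulfonate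
Product: 13 2-bromo-6-[(1Z,3S)-3-hydroxy-3,7-dimethylocta-1,6-dien-1-yl]-4-[(triisopropylsilyl)oxy]phenyl 4-methylbenzenesulfonate
Conditions: H2 (1 atm), Pd/CaCO3 poisoned with Pb(OAc)2 (Lindlar catalyst), quinoline, EtOAc, rt
Reagents that add atoms: none
Why: Lindlar semihydrogenation: syn delivery of H2 on the poisoned palladium surface should give the (Z)-alkene that places the carbinol oxygen within reach of the tosylate-bearing carbon, while the aryl bromide, the tosylate and the trisubstituted alkene are left alone.

Step 10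
Reactants: 13 2-bromo-6-[(1Z,3S)-3-hydroxy-3,7-dimethylocta-1,6-dien-1-yl]-4-[(triisopropylsilyl)oxy]phenyl 4-methylbenzenesulfonate, 14 iodomethane
Product: 19 (2S)-2,8-dimethyl-2-(4-methylpent-3-en-1-yl)-6-[(triisopropylsilyl)oxy]-2H-chromene, via lithium alkoxide 15 (not isolated), via C8-lithio tosylate 16 (not isolated), via aryne alkoxide 17 (not isolated), via 8-lithiochromene 18 (not isolated)
Conditions: MeLi (1.0 equiv), THF, −78 °C; n-BuLi (1.05 equiv), −78 to −20 °C; MeI (3 equiv), −78 °C to rt
Reagents that add atoms: iodomethane (compound 14), CI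
Why: Proposed new method: MeLi first turns the tertiary alcohol into lithium alkoxide 15 with methane as the only by-product, n-BuLi then exchanges the bromine on the future C8 to give 16, and on warming 16 loses lithium tosylate to form the C8–C8a aryne 17, whose in-plane π bond is attacked at C8a by the alkoxide held on the (Z)-alkene, leaving aryllithium 18, which iodomethane methylates at C8. The closest known reaction types are the capture of arynes by pendant alcohols to give chromans with an electrophile entering at C8, aryne generation from 2-haloaryl sulfonates by halogen–metal exchange, and the addition of metal heteroatom nucleophiles to arynes followed by electrophilic quench of the aryl metal; the (Z)-alkenyl tether and the C-methyl quench are the new elements. The one ring formed, the 2H-pyran ring (O1, C2, C3, C4, C4a, C8a), closes in a 6-exo-dig mode with respect to the aryne bond. No stereocentre is created: the C2–O bond is never broken, so the (S)-carbinol becomes (S)-C2 unchanged, which an ionising cyclodehydration of a tertiary allylic alcohol could not guarantee. The step needs regioselectivity (oxygen to C8a, carbon to C8), which the tether secures because attack at C8 would need a ring bridging meta positions, and which the inductively withdrawing C6 silyloxy group, meta to the developing C8 carbanion, supports. It also needs the aryne to meet no external nucleophile and the aryl anion no proton source, which is secured by pre-forming the alkoxide, by using a single equivalent of n-BuLi that is consumed in the fast exchange before the slower tosylate loss begins, and by keeping the mixture aprotic until iodomethane is added.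

Step 11
Reactants: 19 (2S)-2,8-dimethyl-2-(4-methylpent-3-en-1-yl)-6-[(triisopropylsilyl)oxy]-2H-chromene
Product: 20 (2E)-5-{(2S)-2,8-dimethyl-6-[(triisopropylsilyl)oxy]-2H-chromen-2-yl}-2-methylpent-2-en-1-ol
Conditions: SeO2 (0.3 equiv), t-BuOOH (3 equiv), salicylic acid (10 mol%), CH2Cl2, 0 °C to rt
Reagents that add atoms: selenium dioxide, O=[Se]=O (oxygen carrier); tert-butyl hydroperoxide, CC(C)(C)OO (terminal oxidant)
Why: Catalytic SeO2 allylic oxidation with t-BuOOH as re-oxidant (ene reaction, then [2,3]-sigmatropic shift) is selective for the (E)-methyl group at the more substituted end of a trisubstituted alkene, and the chromene C3=C4 bond offers no allylic hydrogen.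

Step 12
Reactants: 20 (2E)-5-{(2S)-2,8-dimethyl-6-[(triisopropylsilyl)oxy]-2H-chromen-2-yl}-2-methylpent-2-en-1-ol
Product: 21 (2S)-2-[(3E)-5-bromo-4-methylpent-3-en-1-yl]-2,8-dimethyl-6-[(triisopropylsilyl)oxy]-2H-chromene
Conditions: CBr4, PPh3, CH2Cl2, 0 °C
Reagents that add atoms: tetrabromomethane, BrC(Br)(Br)Br
Why: Appel bromination should convert the primary allylic alcohol into the bromide under neutral conditions without allylic transposition or loss of the (E)-geometry; the bromide is used at once.

Step 13
Reactants: 6 (3S)-3,7-dimethyloct-6-en-1-yn-3-ol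
Product: 22 (1E,3S)-3,7-dimethyl-1-(tributylstannyl)octa-1,6-dien-3-ol
Conditions: Bu3SnH (1.1 equiv), PdCl2(PPh3)2 (2 mol%), THF, 0 °C
Reagents that add atoms: tributyltin hydride, CCCC[SnH](CCCC)CCCC
Why: Palladium-catalysed hydrostannation: syn addition of Sn–H with tin at the unhindered terminal carbon of the tertiary propargylic alcohol should give the (E)-vinylstannane, the trisubstituted alkene being inert.

Step 14
Reactants: 21 (2S)-2-[(3E)-5-bromo-4-methylpent-3-en-1-yl]-2,8-dimethyl-6-[(triisopropylsilyl)oxy]-2H-chromene, 22 (1E,3S)-3,7-dimethyl-1-(tributylstannyl)octa-1,6-dien-3-ol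
Product: 23 (3E,6E,8S)-1-{(2S)-2,8-dimethyl-6-[(triisopropylsilyl)oxy]-2H-chromen-2-yl}-4,8,12-trimethyltrideca-3,6,11-trien-8-ol
Conditions: Pd2(dba)3 (2.5 mol%), AsPh3 (10 mol%), NMP, rt
Reagents that add atoms: none
Why: Stille coupling of an allylic bromide with a vinylstannane should join C5' to C6' at the primary allyl terminus with retention of both alkene geometries; it tolerates the free tertiary alcohol, and 21 holds no other carbon–halogen bond.

Step 15
Reactants: 23 (3E,6E,8S)-1-{(2S)-2,8-dimethyl-6-[(triisopropylsilyl)oxy]-2H-chromen-2-yl}-4,8,12-trimethyltrideca-3,6,11-trien-8-ol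
Product: 24 (2S)-2-[(3E,6E,8S)-8-hydroxy-4,8,12-trimethyltrideca-3,6,11-trien-1-yl]-2,8-dimethyl-2H-chromen-6-ol
Conditions: Bu4NF, AcOH (1:1), THF, 0 °C to rt
Reagents that add atoms: none
Why: Fluoride-induced cleavage of the aryl silyl ether, driven by the Si–F bond and buffered with acetic acid so that the electron-rich phenol is released without standing as a phenoxide; the tertiary allylic alcohol and the alkenes are unaffected.

Compound list
1 | geraniol | CC(C)=CCC/C(C)=C/CO | starting material
2 | [(2S,3S)-3-methyl-3-(4-methylpent-3-en-1-yl)oxiran-2-yl]methanol | CC(C)=CCC[C@]1(C)O[C@H]1CO | intermediate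
3 | (2R,3S)-2-(chloromethyl)-3-methyl-3-(4-methylpent-3-en-1-yl)oxirane | CC(C)=CCC[C@]1(C)O[C@H]1CCl | intermediate
4 | lithium (1E,3S)-1-chloro-3,7-dimethylocta-1,6-dien-3-olate (drawn as the E isomer expected from anti-periplanar opening; either isomer leads to the alkyne) | CC(C)=CCC[C@](C)([O-])/C=C/Cl.[Li+] | intermediate (not isolated)
5 | dilithium salt (alkynide and alkoxide) of (3S)-3,7-dimethyloct-6-en-1-yn-3-ol | CC(C)=CCC[C@](C)([O-])C#[C-].[Li+].[Li+] | intermediate (not isolated)
6 | (3S)-3,7-dimethyloct-6-en-1-yn-3-ol | CC(C)=CCC[C@](C)(O)C#C | intermediate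
7 | hydroquinone | Oc1ccc(O)cc1 | starting material
8 | 4-[(triisopropylsilyl)oxy]phenol | CC(C)[Si](Oc1ccc(O)cc1)(C(C)C)C(C)C | intermediate
9 | 2-bromo-4-[(triisopropylsilyl)oxy]phenol | CC(C)[Si](Oc1ccc(O)c(Br)c1)(C(C)C)C(C)C | intermediate
10 | 2-bromo-6-iodo-4-[(triisopropylsilyl)oxy]phenol | CC(C)[Si](Oc1cc(I)c(O)c(Br)c1)(C(C)C)C(C)C | intermediate
11 | 2-bromo-6-iodo-4-[(triisopropylsilyl)oxy]phenyl 4-methylbenzenesulfonate | Cc1ccc(cc1)S(=O)(=O)Oc1c(Br)cc(O[Si](C(C)C)(C(C)C)C(C)C)cc1I | intermediate
12 | 2-bromo-6-[(3S)-3-hydroxy-3,7-dimethyloct-6-en-1-yn-1-yl]-4-[(triisopropylsilyl)oxy]phenyl 4-methylbenzenesulfonate | CC(C)=CCC[C@](C)(O)C#Cc1cc(O[Si](C(C)C)(C(C)C)C(C)C)cc(Br)c1OS(=O)(=O)c1ccc(C)cc1 | intermediate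
13 | 2-bromo-6-[(1Z,3S)-3-hydroxy-3,7-dimethylocta-1,6-dien-1-yl]-4-[(triisopropylsilyl)oxy]phenyl 4-methylbenzenesulfonate (phenyl C1 = future C8a, C2 = future C8, C6 = future C4a) | CC(C)=CCC[C@](C)(O)/C=C\c1cc(O[Si](C(C)C)(C(C)C)C(C)C)cc(Br)c1OS(=O)(=O)c1ccc(C)cc1 | intermediate
14 | iodomethane | CI | starting material
15 | lithium alkoxide of 13: lithium (1Z,3S)-1-{3-bromo-2-(tosyloxy)-5-[(triisopropylsilyl)oxy]phenyl}-3,7-dimethylocta-1,6-dien-3-olate | CC(C)=CCC[C@](C)([O-])/C=C\c1cc(O[Si](C(C)C)(C(C)C)C(C)C)cc(Br)c1OS(=O)(=O)c1ccc(C)cc1.[Li+] | intermediate (not isolated)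
16 | aryllithium from 15 with lithium in place of bromine (future C8), alkoxide retained | CC(C)=CCC[C@](C)([O-])/C=C\c1cc(O[Si](C(C)C)(C(C)C)C(C)C)cc([Li])c1OS(=O)(=O)c1ccc(C)cc1.[Li+] | intermediate (not isolated)
17 | aryne (triple bond between future C8 and C8a) carrying the (1Z,3S)-lithium alkoxide side chain and the 5-silyloxy group | CC(C)=CCC[C@](C)([O-])/C=C\C1=CC(O[Si](C(C)C)(C(C)C)C(C)C)=CC#C1.[Li+] | intermediate (not isolated)
18 | {(2S)-2-methyl-2-(4-methylpent-3-en-1-yl)-6-[(triisopropylsilyl)oxy]-2H-chromen-8-yl}lithium | CC(C)=CCC[C@@]1(C)C=Cc2cc(O[Si](C(C)C)(C(C)C)C(C)C)cc([Li])c2O1 | intermediate (not isolated)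
19 | (2S)-2,8-dimethyl-2-(4-methylpent-3-en-1-yl)-6-[(triisopropylsilyl)oxy]-2H-chromene | CC(C)=CCC[C@@]1(C)C=Cc2cc(O[Si](C(C)C)(C(C)C)C(C)C)cc(C)c2O1 | intermediate
20 | (2E)-5-{(2S)-2,8-dimethyl-6-[(triisopropylsilyl)oxy]-2H-chromen-2-yl}-2-methylpent-2-en-1-ol | OC/C(C)=C/CC[C@@]1(C)C=Cc2cc(O[Si](C(C)C)(C(C)C)C(C)C)cc(C)c2O1 | intermediate
21 | (2S)-2-[(3E)-5-bromo-4-methylpent-3-en-1-yl]-2,8-dimethyl-6-[(triisopropylsilyl)oxy]-2H-chromene | BrC/C(C)=C/CC[C@@]1(C)C=Cc2cc(O[Si](C(C)C)(C(C)C)C(C)C)cc(C)c2O1 | intermediate
22 | (1E,3S)-3,7-dimethyl-1-(tributylstannyl)octa-1,6-dien-3-ol | CC(C)=CCC[C@](C)(O)/C=C/[Sn](CCCC)(CCCC)CCCC | intermediate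
23 | (3E,6E,8S)-1-{(2S)-2,8-dimethyl-6-[(triisopropylsilyl)oxy]-2H-chromen-2-yl}-4,8,12-trimethyltrideca-3,6,11-trien-8-ol | CC(C)=CCC[C@](C)(O)/C=C/C/C(C)=C/CC[C@@]1(C)C=Cc2cc(O[Si](C(C)C)(C(C)C)C(C)C)cc(C)c2O1 | intermediate
24 | (2S)-2-[(3E,6E,8S)-8-hydroxy-4,8,12-trimethyltrideca-3,6,11-trien-1-yl]-2,8-dimethyl-2H-chromen-6-ol | CC(C)=CCC[C@](C)(O)/C=C/C/C(C)=C/CC[C@@]1(C)C=Cc2cc(O)cc(C)c2O1 | target

Total step count: 15.
Longest linear sequence: 11 steps (hydroquinone 7 to target 24 through steps 4–12, 14 and 15); the geraniol branch reaches the target in 10.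

Steps most likely to fail

1. Step 10 (proposed new method). The alkyllithium may attack the sulfonyl sulfur, or the sulfonyl group may migrate to the lithiated carbon, in place of tosylate loss. The aryne may also be intercepted by a stray nucleophile, or the C8 aryllithium may be protonated or butylated before it meets iodomethane. The fallback uses known chemistry only: the methyl group is placed on the arene beforehand and the O1–C8a bond is made by palladium-catalysed intramolecular aryl etherification of the tertiary alcohol (Buchwald–Hartwig type). It sets out from alkynol 6 and returns to the route at 19. Commercial 4-amino-3-methylphenol is O-silylated (i-Pr3SiCl, imidazole, DMF) to 2-methyl-4-[(triisopropylsilyl)oxy]aniline F1. Iodination ortho to the amino group (I2, NaHCO3) gives 2-iodo-6-methyl-4-[(triisopropylsilyl)oxy]aniline F2. Sandmeyer bromination (t-BuONO, CuBr2, MeCN) gives (4-bromo-3-iodo-5-methylphenoxy)triisopropylsilane F3. Iodide-selective Sonogashira coupling with 6 (PdCl2(PPh3)2, CuI, Et3N) should give (3S)-1-{2-bromo-3-methyl-5-[(triisopropylsilyl)oxy]phenyl}-3,7-dimethyloct-6-en-1-yn-3-ol F4. Lindlar semihydrogenation as in step 9 should give (1Z,3S)-1-{2-bromo-3-methyl-5-[(triisopropylsilyl)oxy]phenyl}-3,7-dimethylocta-1,6-dien-3-ol F5. Pd(OAc)2 with 2-(di-tert-butylphosphino)-1,1'-binaphthyl and Cs2CO3 in toluene at 80 °C then closes the ring to 19. A tertiary alkoxide on palladium has no hydrogen for β-hydride elimination, and the C2–O bond is again untouched.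

2. Step 11. Oxidation may stall, run on to the enal, or stray to the (Z)-methyl group or the electron-rich chromene. The fallback replaces C–H oxidation by olefin cross-metathesis; it sets out from 19 and returns at 20. Treatment of 19 with methacrolein and the second-generation Hoveyda–Grubbs catalyst (CH2Cl2, 40 °C) exchanges the isopropylidene terminus and should give (2E)-5-{(2S)-2,8-dimethyl-6-[(triisopropylsilyl)oxy]-2H-chromen-2-yl}-2-methylpent-2-enal F6. Luche reduction (NaBH4, CeCl3·7H2O, MeOH, 0 °C) then gives 20.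

3. Step 14. The (E)-trisubstituted alkene may lose its geometry through syn–anti isomerisation of the π-allylpalladium intermediate, coupling may occur at the wrong allyl terminus, or the stannane may be lost to protodestannylation or homocoupling. The fallback avoids allylpalladium and tin; it sets out from 21 and 6 and returns at 23. Copper-mediated SN2 coupling of the terminal alkyne 6 with bromide 21 (CuI, NaI, Cs2CO3, DMF, rt) should give the skipped enyne (3E,8S)-1-{(2S)-2,8-dimethyl-6-[(triisopropylsilyl)oxy]-2H-chromen-2-yl}-4,8,12-trimethyltrideca-3,11-dien-6-yn-8-ol F7. Hydroxyl-directed trans-hydroalumination with NaAlH2(OCH2CH2OCH3)2 (THF, 0 °C to rt), followed by protonation, reduces the propargylic alkyne to the (E)-alkene and gives 23.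

Further compounds
F1 | step 10 | 2-methyl-4-[(triisopropylsilyl)oxy]aniline | Cc1cc(O[Si](C(C)C)(C(C)C)C(C)C)ccc1N
F2 | step 10 | 2-iodo-6-methyl-4-[(triisopropylsilyl)oxy]aniline | Cc1cc(O[Si](C(C)C)(C(C)C)C(C)C)cc(I)c1N
F3 | step 10 | (4-bromo-3-iodo-5-methylphenoxy)triisopropylsilane | Cc1cc(O[Si](C(C)C)(C(C)C)C(C)C)cc(I)c1Br
F4 | step 10 | (3S)-1-{2-bromo-3-methyl-5-[(triisopropylsilyl)oxy]phenyl}-3,7-dimethyloct-6-en-1-yn-3-ol | CC(C)=CCC[C@](C)(O)C#Cc1cc(O[Si](C(C)C)(C(C)C)C(C)C)cc(C)c1Br
F5 | step 10 | (1Z,3S)-1-{2-bromo-3-methyl-5-[(triisopropylsilyl)oxy]phenyl}-3,7-dimethylocta-1,6-dien-3-ol | CC(C)=CCC[C@](C)(O)/C=C\c1cc(O[Si](C(C)C)(C(C)C)C(C)C)cc(C)c1Br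
F6 | step 11 | (2E)-5-{(2S)-2,8-dimethyl-6-[(triisopropylsilyl)oxy]-2H-chromen-2-yl}-2-methylpent-2-enal | O=C/C(C)=C/CC[C@@]1(C)C=Cc2cc(O[Si](C(C)C)(C(C)C)C(C)C)cc(C)c2O1
F7 | step 14 | (3E,8S)-1-{(2S)-2,8-dimethyl-6-[(triisopropylsilyl)oxy]-2H-chromen-2-yl}-4,8,12-trimethyltrideca-3,11-dien-6-yn-8-ol | CC(C)=CCC[C@](C)(O)C#CC/C(C)=C/CC[C@@]1(C)C=Cc2cc(O[Si](C(C)C)(C(C)C)C(C)C)cc(C)c2O1
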